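**Retrosynthetic overview**
1. The target comes from O-acetylation of the free (S)-2-hydroxypropyl hydroxyquinone. That compound comes from aerobic para-oxygenation and alkaline unmasking of a 2-alkyl-3-ethoxy-1-naphthol.
2. The naphthol comes from a light-driven benzannulation of (2,4,5-trimethoxyphenyl)ketene with a chiral ethyl ynol ether. One operation makes C8a–C1 (aryl shift), C1–C2, C3–C4 and C4–C4a (quinone numbering).
3. The ketene comes from photolysis of a β-keto sulfoxonium ylide, itself made from 2,4,5-trimethoxybenzoic acid and trimethylsulfoxonium iodide.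
4. The ynol ether comes from ethoxyacetylene and (S)-propylene oxide, which supplies the only stereocentre.
5. Ring order: the benzenoid ring is bought, a transient cyclobutenone forms and opens, then the six-membered (later quinone) ring closes.

Assumption: the target is taken exactly as drawn, i.e. 3-[(2S)-2-acetoxypropyl]-2-hydroxy-5,6,8-trimethoxy-1,4-naphthoquinone (the [C@H] centre reads S).

**Step 1**
Reactants: 1 2,4,5-trimethoxybenzoic acid; 2 trimethylsulfoxonium iodide
Product: 5 2-[dimethyl(oxo)-λ6-sulfanylidene]-1-(2,4,5-trimethoxyphenyl)ethan-1-one, via dimethylsulfoxonium methylide 3 (not isolated), via 2,4,5-trimethoxybenzoyl imidazolide 4 (not isolated)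
Conditions: 1, CDI, THF, rt; separately 2 (3.3 equiv), KOtBu (3.0 equiv), THF, reflux; combine, 0 °C → rt
Reagents that add atoms: 1,1'-carbonyldiimidazole, O=C(n1ccnc1)n1ccnc1 (its imidazolyl group stays only in intermediate 4)
Why: Acylation of the Corey–Chaykovsky methylide by an activated acid gives a β-keto sulfoxonium salt that is deprotonated at once to the stabilised ylide, which stops over-addition; no stereocentre is involved.

**Step 2**
Reactants: 6 ethoxyacetylene; 7 (S)-propylene oxide
Product: 10 (2S)-5-ethoxypent-4-yn-2-yl acetate, via lithium ethoxyacetylide 8 (not isolated), via lithium (2S)-5-ethoxypent-4-yn-2-olate 9 (not isolated)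
Conditions: n-BuLi, THF, −78 °C; 7 (1.3 equiv), DMPU, −78 °C → rt, 16 h (sealed); Ac2O, 0 °C → rt; NaHCO3 work-up, Et3N-deactivated silica
Reagents that add atoms: acetic anhydride, CC(=O)OC(C)=O; n-butyllithium, [Li]CCCC (lithium in 8 and 9 only)
Why: SN2 opening of the terminal epoxide at its CH2 by a lithium acetylide (epoxide alkynylation) never touches the C–O bond of the stereocentre, so the purchased (S) configuration carries over unchanged, and the free lithium alkoxide is O-acylated in the same pot to hide the OH from the ketene of step 3.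

**Step 3**
Reactants: 5 β-keto sulfoxonium ylide; 10 (2S)-5-ethoxypent-4-yn-2-yl acetate
Product: 14 (2S)-1-(3-ethoxy-1-hydroxy-5,7,8-trimethoxynaphthalen-2-yl)propan-2-yl acetate, via aryl ketene 11 (not isolated), via cyclobutenone 12 (not isolated), via dienylketene 13 (not isolated)
Conditions: hν (300–320 nm), 10 (1.8 equiv), degassed ClCH2CH2Cl (0.03 M), FEP flow coil, 20 °C; then 80 °C, 2 h
Reagents that add atoms: none
Why: Proposed new method: UV excitation of the β-keto sulfoxonium ylide should expel DMSO, as N2 leaves a diazoketone, with 1,2-shift of the electron-rich aryl group (photo-Wolff) to give ketene 11; the nucleophilic β-carbon of ynol ether 10 then attacks the ketene carbonyl in a regioselective [2+2] to 12, which opens (4π, light or heat) to 13 and closes (6π) on the only free ortho carbon before tautomerising to 14, placing the alkyl chain next to the new OH and the OEt next to the new CH; the closest known reaction types are the Danheiser photochemical benzannulation of α-diazoketones with ynol ethers and the photolysis of β-keto sulfoxonium ylides to ketenes trapped by alcohols, whereas alkyne trapping of an ylide-derived ketene is not known; the remote stereocentre is untouched.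

**Step 4**
Reactants: 14 naphthol acetate
Product: 16 2-hydroxy-3-[(2S)-2-hydroxypropyl]-5,6,8-trimethoxynaphthalene-1,4-dione, via ethoxyquinone acetate 15 (not isolated)
Conditions: O2 (1 atm), Co(salen) (10 mol %), MeCN, rt, dark; Ar purge, 2 M aq KOH (6 equiv), rt → 40 °C; 1 M HCl, 0 °C
Reagents that add atoms: dioxygen, O=O; potassium hydroxide, [K+].[OH-]
Why: Salcomine-type aerobic para-oxygenation of a 4-unsubstituted 1-naphthol gives quinone 15, and hydroxide then cleaves both the acetate (saponification) and the vinylogous ethyl ester (addition–elimination at C2) because the resonance-stabilised 2-oxidoquinone anion is the thermodynamic sink; the sp3 C–O bond of the stereocentre is never broken, so (S) is kept.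

**Step 5**
Reactants: 16 hydroxyquinone alcohol
Product: 18 3-[(2S)-2-acetoxypropyl]-2-hydroxy-5,6,8-trimethoxynaphthalene-1,4-dione (target), via diacetate 17 (not isolated)
Conditions: Ac2O–pyridine (1:2), DMAP (5 mol %), 0 °C, dark; then H2O, rt, 1 h
Reagents that add atoms: acetic anhydride, CC(=O)OC(C)=O
Why: DMAP-catalysed exhaustive acetylation at high Ac2O concentration esterifies the secondary alcohol with retention, and the co-formed C2 enol acetate, a vinylogous mixed anhydride, is hydrolysed selectively by water/pyridine while the alkyl acetate persists (chemoselective acylation/hydrolysis).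

**Compound list**
1 | 2,4,5-trimethoxybenzoic acid | COc1cc(OC)c(C(=O)O)cc1OC | starting material
2 | trimethylsulfoxonium iodide | C[S+](C)(C)=O.[I-] | starting material
3 | dimethylsulfoxonium methylide | C[S+](C)(=O)[CH2-] | intermediate
4 | 2,4,5-trimethoxybenzoyl imidazolide | COc1cc(OC)c(C(=O)n2ccnc2)cc1OC | intermediate
5 | 2-[dimethyl(oxo)-λ6-sulfanylidene]-1-(2,4,5-trimethoxyphenyl)ethan-1-one | COc1cc(OC)c(C(=O)C=S(C)(C)=O)cc1OC | intermediate
6 | ethoxyacetylene | CCOC#C | starting material
7 | (S)-propylene oxide | C[C@H]1CO1 | starting material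
8 | lithium ethoxyacetylide | CCOC#C[Li] | intermediate
9 | lithium (2S)-5-ethoxypent-4-yn-2-olate | CCOC#CC[C@H](C)[O-].[Li+] | intermediate
10 | (2S)-5-ethoxypent-4-yn-2-yl acetate | CCOC#CC[C@H](C)OC(C)=O | intermediate
11 | (2,4,5-trimethoxyphenyl)ketene | O=C=Cc1cc(OC)c(OC)cc1OC | intermediate
12 | 2-[(2S)-2-acetoxypropyl]-3-ethoxy-4-(2,4,5-trimethoxyphenyl)cyclobut-2-en-1-one (both C4 epimers) | CCOC1=C(C[C@H](C)OC(C)=O)C(=O)C1c1cc(OC)c(OC)cc1OC | intermediate
13 | (3E)-2-[(2S)-2-acetoxypropyl]-3-ethoxy-4-(2,4,5-trimethoxyphenyl)buta-1,3-dien-1-one | O=C=C(C[C@H](C)OC(C)=O)/C(OCC)=C\c1cc(OC)c(OC)cc1OC | intermediate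
14 | (2S)-1-(3-ethoxy-1-hydroxy-5,7,8-trimethoxynaphthalen-2-yl)propan-2-yl acetate | COc1cc(OC)c2cc(OCC)c(C[C@H](C)OC(C)=O)c(O)c2c1OC | intermediate
15 | 3-[(2S)-2-acetoxypropyl]-2-ethoxy-5,6,8-trimethoxynaphthalene-1,4-dione | COc1cc(OC)c2c(c1OC)C(=O)C(C[C@H](C)OC(C)=O)=C(OCC)C2=O | intermediate
16 | 2-hydroxy-3-[(2S)-2-hydroxypropyl]-5,6,8-trimethoxynaphthalene-1,4-dione | COc1cc(OC)c2c(c1OC)C(=O)C(C[C@H](C)O)=C(O)C2=O | intermediate
17 | 2-acetoxy-3-[(2S)-2-acetoxypropyl]-5,6,8-trimethoxynaphthalene-1,4-dione | COc1cc(OC)c2c(c1OC)C(=O)C(C[C@H](C)OC(C)=O)=C(OC(C)=O)C2=O | intermediate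
18 | 3-[(2S)-2-acetoxypropyl]-2-hydroxy-5,6,8-trimethoxynaphthalene-1,4-dione (CNP0321270.1) | COc1cc(OC)c2c(c1OC)C(=O)C(C[C@H](C)OC(C)=O)=C(O)C2=O | target

**Totals**
- Total step count: 5.
- Longest linear sequence: 4 (1 → 5 → 14 → 16 → 18, or 6/7 → 10 → 14 → 16 → 18).

**Three steps most likely to fail**

*Step 3, the new step.*
- The ylide may photolyse inefficiently or recombine with DMSO.
- A free ketocarbene may be intercepted by the ortho-methoxy group.
- Ketene 11 may be consumed by DMSO, by unreacted 5 or by product 14.
- The fallback uses known chemistry and sets out from 1. Oxalyl chloride with catalytic DMF gives 2,4,5-trimethoxybenzoyl chloride F1. Diazomethane and Et3N in ether at 0 °C convert it into 2-diazo-1-(2,4,5-trimethoxyphenyl)ethan-1-one F2.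
- Irradiating F2 with 10 in ClCH2CH2Cl (254–300 nm) and then heating at 80 °C is the established diazoketone form of the Danheiser benzannulation. It comes back to the route at 14.

*Step 4.*
- The very electron-rich naphthol may dimerise or over-oxidise.
- Direct hydroxide attack at the hindered C2 of 15 may stall.
- The fallback sets out from 14. Teuber oxidation with Fremy's salt in buffered aqueous acetone is followed by isolation of 15.
- Catalytic NaOEt in dry EtOH then transfers the acetyl group to ethanol. The freed alkoxide displaces ethoxide intramolecularly (5-exo addition–elimination) to give (2S)-5,6,8-trimethoxy-2-methyl-2,3-dihydronaphtho[2,3-b]furan-4,9-dione F3.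
- This cyclic vinylogous ester is opened at the sp2 carbon by warm dilute NaOH and then cold acid, with the configuration retained. The sequence comes back at 16.

*Step 5.*
- The enol may be acetylated before the alcohol. The still-free alcohol can then displace acetate at C2 and close a dihydrofuran instead of being acylated.
- The fallback sets out from 16 and removes the electrophilic quinone first. Reductive peracetylation (Zn dust, Ac2O, pyridine, DMAP) gives (2S)-1-(1,3,4-triacetoxy-5,7,8-trimethoxynaphthalen-2-yl)propan-2-yl acetate F4.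
- The three aryl acetates are cleaved chemoselectively by aminolysis (pyrrolidine, MeCN, 0 °C), which leaves the alkyl acetate intact. The resulting 1,2,4-trihydroxynaphthalene autoxidises in air, and the sequence comes back at 18.

**Further compounds**
F1 | step 3 | 2,4,5-trimethoxybenzoyl chloride | COc1cc(OC)c(C(=O)Cl)cc1OC
F2 | step 3 | 2-diazo-1-(2,4,5-trimethoxyphenyl)ethan-1-one | COc1cc(OC)c(C(=O)C=[N+]=[N-])cc1OC
F3 | step 4 | (2S)-5,6,8-trimethoxy-2-methyl-2,3-dihydronaphtho[2,3-b]furan-4,9-dione | COc1cc(OC)c2c(c1OC)C(=O)C3=C(O[C@@H](C)C3)C2=O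
F4 | step 5 | (2S)-1-(1,3,4-triacetoxy-5,7,8-trimethoxynaphthalen-2-yl)propan-2-yl acetate | COc1cc(OC)c2c(OC(C)=O)c(OC(C)=O)c(C[C@H](C)OC(C)=O)c(OC(C)=O)c2c1OC
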